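Retrosynthesis (labdane numbering): cut C12–C13 (Negishi coupling with a Z-iodobutenoic acid). Reset C2 (acetate ← axial alcohol ← ketone ← equatorial alcohol). Cut C9–C10 and C4–C5 in one retro-cascade, re-tying O2 to C4 as a 2,2-dimethyloxetane. The acyclic chain falls apart at C5–C6 (B-alkyl Suzuki–Miyaura).
Enabling feature: O2 lies 1,3 to the gem-dimethyl carbon C4, and C4 / C5=C10 / C9=C8(C17H3) are spaced as an E,E-1,5-diene. A C4 radical released from an O2–C4 oxetane can therefore close ring A, then ring B, and end as the C8=C17 methylene.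
Forward order of rings: the temporary oxetane is made in step 3. In step 9 it is opened, ring A closes and ring B closes last. The side chain is joined in the last step.
Stereochemistry: C2 is bought with (S)-epichlorohydrin. Held equatorial as its titanium alkoxide, it relays to C5, C10 and C9 through a chair-chair cascade. C2 is then erased and rebuilt axial (2β) by hydride attack anti to the axial C19 and C20 methyls.
Alkene geometry: E C5=C10 comes from syn borylcupration/methylation, E C8=C9 from SeO2 oxidation of the E methyl group, and Z C13=C14 from anti hydroiodination. All couplings run with retention.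

Key step: step 9

Assumption: labdane numbering is used for all compounds (C17 = exocyclic CH2, C19 and C20 = axial methyls on C4 and C10, α/β as in the usual labdane drawing), and 1, 8 and 17 are taken as catalogue chemicals.

Step 1
Reactants: 1 (S)-epichlorohydrin
Product: 2 (S)-1-chloro-4-methylpent-4-en-2-ol
Conditions: isopropenylmagnesium bromide, CuI (cat.), THF, −40 to 0 °C; aqueous work-up
Reagents that add atoms: isopropenylmagnesium bromide, C=C(C)[Mg]Br
Why: Copper-catalysed Grignard opening of a terminal epoxide takes place at the unsubstituted epoxide carbon faster than chloride displacement, so the C2–O bond and the configuration bought with 1 stay untouched.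

Step 2
Reactants: 2 (S)-1-chloro-4-methylpent-4-en-2-ol
Product: 4 (S)-6-methylhept-6-en-1-yn-4-ol, via epoxide 3 (not isolated)
Conditions: lithium acetylide–ethylenediamine complex (excess), DMSO, 0 °C to rt; aqueous work-up
Reagents that add atoms: lithium acetylide, [Li]C#C
Why: The base closes the chlorohydrin to the terminal epoxide and the acetylide opens it by SN2 at the CH2 terminus (epoxide alkynylation), again without touching the C2–O bond.

Step 3
Reactants: 4 (S)-6-methylhept-6-en-1-yn-4-ol
Product: 5 (R)-2,2-dimethyl-4-(prop-2-yn-1-yl)oxetane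
Conditions: [N,N'-bis(3,5-di-tert-butylsalicylidene)-1,2-cyclohexanediaminato]cobalt (cat., divalent cobalt), N-fluoro-2,4,6-trimethylpyridinium tetrafluoroborate, PhSiH3, PhCF3, rt
Reagents that add atoms: none
Why: Cobalt-hydride hydrogen-atom transfer to the 1,1-disubstituted alkene followed by radical-polar crossover lets the C2 hydroxyl capture the tertiary C4 centre (Mukaiyama-type cycloisomerisation of homoallylic alcohols to 2,2-disubstituted oxetanes), which forms the C4–O bond, leaves C2 and its configuration alone, needs no alkoxide that could fragment, and is run at the alkyne stage because a terminal alkyne is a poor partner for the tertiary centre whereas a 1,5-disposed alkene would cyclise.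

Step 4
Reactants: 5 (R)-2,2-dimethyl-4-(prop-2-yn-1-yl)oxetane
Product: 6 2-{(E)-3-[(2R)-4,4-dimethyloxetan-2-yl]-2-methylprop-1-en-1-yl}-4,4,5,5-tetramethyl-1,3,2-dioxaborolane
Conditions: CuCl (cat.), Xantphos (cat.), NaOt-Bu, B2pin2, MeI, THF, rt
Reagents that add atoms: bis(pinacolato)diboron, CC1(C)OB(OC1(C)C)B1OC(C)(C)C(C)(C)O1; iodomethane, CI
Why: In this copper-catalysed alkylboration, syn borylcupration puts boron on the terminal and copper on the internal alkyne carbon, and methylation of the alkenylcopper with retention gives the E trisubstituted C5=C10 alkene under basic, Lewis-acid-free conditions that spare the oxetane, which an organoaluminium carbometalation would not.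

Step 5
Reactants: 6 alkenylboronate
Product: 7 (R)-4-[(E)-3-iodo-2-methylprop-2-en-1-yl]-2,2-dimethyloxetane
Conditions: NaOH (aqueous), then I2, THF, 0 °C
Reagents that add atoms: iodine, II
Why: Iodinolysis of the hydroxyboronate ate complex (iododeboronation) replaces boron by iodine with retention, so the E iodoalkene needed for the coupling results.

Step 6
Reactants: 8 5-bromo-2-methylpent-2-ene
Product: 9 (E)-5-bromo-2-methylpent-2-enal
Conditions: SeO2, 1,4-dioxane, 80 °C
Reagents that add atoms: selenium dioxide, O=[Se]=O
Why: Riley allylic oxidation (ene reaction followed by a [2,3]-sigmatropic shift) attacks the E methyl group of the trisubstituted alkene, which fixes the E geometry of the later C8=C9 bond.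

Step 7
Reactants: 9 (E)-5-bromo-2-methylpent-2-enal
Product: 10 (E)-6-bromo-3-methylhexa-1,3-diene
Conditions: methyltriphenylphosphonium bromide, KN(SiMe3)2, THF, −78 to 0 °C
Reagents that add atoms: methyltriphenylphosphonium bromide, C[P+](c1ccccc1)(c1ccccc1)c1ccccc1.[Br-]
Why: Wittig methylenation of the unhindered enal is faster at low temperature than γ-deprotonation or alkylation of the ylide by the primary bromide.

Step 8
Reactants: 10 (E)-6-bromo-3-methylhexa-1,3-diene; 7 (R)-4-[(E)-3-iodo-2-methylprop-2-en-1-yl]-2,2-dimethyloxetane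
Product: 12 (R)-4-[(2E,6E)-9-bromo-2,6-dimethylnona-2,6-dien-1-yl]-2,2-dimethyloxetane, via alkylborane 11 (not isolated)
Conditions: 9-BBN, THF, 0 °C to rt; then 7, Pd(dppf)Cl2 (cat.), AsPh3 (cat.), Cs2CO3, DMF/H2O, rt
Reagents that add atoms: none
Why: 9-BBN hydroborates only the monosubstituted end of the diene with boron on C6, and the B-alkyl Suzuki–Miyaura coupling joins C6 to C5 with retention under mildly basic conditions to which the oxetane and the primary bromide are inert.

Step 9
Reactants: 12 (R)-4-[(2E,6E)-9-bromo-2,6-dimethylnona-2,6-dien-1-yl]-2,2-dimethyloxetane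
Product: 13 (2S,5S,9S,10S)-12-bromo-13,14,15,16-tetranorlabd-8(17)-en-2α-ol (trans-decalin, H5 α, H9 α, C20 β, 2-OH equatorial)
Conditions: Cp2TiCl2 (2.5 equiv), Mn dust, degassed THF, rt (gives Cp2TiCl); slow addition of 12, rt to 40 °C; aqueous NaH2PO4
Reagents that add atoms: none
Why: Proposed new method: Cp2TiCl (trivalent titanium) binds the oxetane oxygen and transfers one electron, so that strain release and the strong Ti–O bond drive homolysis of the tertiary C4–O bond to a γ-titanoxy C4 radical, the closest known reaction types being the titanocene-mediated radical cascade of epoxypolyprenes and the titanocene-induced reductive opening of simple oxetanes, of which only the combination is new. The C4 radical closes ring A by 6-endo-trig attack on C5 of the E C5=C10 alkene (5-exo attack on the methyl-bearing C10 is sterically retarded), and the tertiary C10 radical so formed closes ring B by a second 6-endo-trig attack on C9 of the E C8=C9 alkene. Both closures pass through chair-like transition states in which the bulky C2–OTiCp2Cl group must be equatorial, because an axial position would be syn-axial to a C4 methyl group and to C20, so this single bought stereocentre selects the face of C5=C10 and thereby fixes C5 (H α) and C10 (C20 β, trans fusion by equatorial bond formation from the chain held equatorial on C5). C9 follows from the E geometry of C8=C9 in the chair, which places the bromoethyl arm equatorial (H9 α). The hindered tertiary C8 radical is met by a second Cp2TiCl and loses its most accessible β hydrogen, one of C17, which gives the exocyclic C8=C17 alkene and Cp2Ti(H)Cl, as in the epoxide cascades. The step needs electron transfer to the oxetane only, cleavage of the tertiary and not the secondary C–O bond, and ring closure faster than radical capture, which should be secured because the strained ether is the only group that Cp2TiCl reduces (isolated alkenes and an unactivated primary bromide are inert), because homolysis follows radical stability as in epoxide opening, and because tertiary radicals combine only slowly with the bulky titanocene.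

Step 10
Reactants: 13 12-bromo-13,14,15,16-tetranorlabd-8(17)-en-2α-ol
Product: 14 (5S,9S,10S)-12-bromo-13,14,15,16-tetranorlabd-8(17)-en-2-one
Conditions: Dess–Martin periodinane, CH2Cl2, 0 °C to rt
Reagents that add atoms: none
Why: Dess–Martin oxidation of an unhindered equatorial secondary alcohol is mild enough for the exocyclic alkene and the bromide, and it erases the relay stereocentre on purpose.

Step 11
Reactants: 14 12-bromo-13,14,15,16-tetranorlabd-8(17)-en-2-one
Product: 15 (2R,5S,9S,10S)-12-bromo-13,14,15,16-tetranorlabd-8(17)-en-2β-ol (2-OH axial)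
Conditions: NaBH4, MeOH/THF, −20 to 0 °C
Reagents that add atoms: none
Why: In this hydride reduction under steric approach control the two axial methyl groups C19 and C20 block the β face at C2, so hydride should arrive from the α face and push the hydroxyl into the axial 2β position of the target.

Step 12
Reactants: 15 12-bromo-13,14,15,16-tetranorlabd-8(17)-en-2β-ol
Product: 16 (2R,5S,9S,10S)-2β-acetoxy-12-bromo-13,14,15,16-tetranorlabd-8(17)-ene
Conditions: Ac2O, DMAP, Et3N, CH2Cl2, rt to 40 °C
Reagents that add atoms: acetic anhydride, CC(=O)OC(C)=O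
Why: DMAP-catalysed acylation through the small N-acetylpyridinium ion reaches even the hindered axial alcohol with retention at C2 and leaves bromide and alkene alone.

Step 13
Reactants: 17 but-2-ynoic acid
Product: 18 (Z)-3-iodobut-2-enoic acid
Conditions: NaI, AcOH, 110 °C
Reagents that add atoms: sodium iodide, [Na+].[I-]
Why: Hydroiodination of the ynoic acid by conjugate addition of iodide and anti protonation gives the Z isomer with iodine cis to the carboxyl group.

Step 14
Reactants: 16 2β-acetoxy-12-bromo-13,14,15,16-tetranorlabd-8(17)-ene; 18 (Z)-3-iodobut-2-enoic acid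
Product: 22 (2R,5S,9S,10S)-2-acetoxylabda-8(17),13Z-dien-15-oic acid (target), via alkylzinc bromide 19 (not isolated), via silyl iodobutenoate 20 (not isolated), via silyl ester 21 (not isolated)
Conditions: 16, Zn dust, I2 (cat.), DMA, 70 °C; separately 18, N,O-bis(trimethylsilyl)acetamide, THF, rt; combine, PdCl2(PPh3)2 (cat.), TMEDA, rt to 40 °C; aqueous citric acid
Reagents that add atoms: none
Why: Direct zinc insertion into the primary bromide tolerates acetate and alkene, the acidic proton of 18 is masked in the flask as a silyl ester so that it cannot quench 19, and the Negishi coupling of a β-iodoenoate proceeds by fast oxidative addition to zerovalent palladium and with retention, which carries the Z geometry of 18 into C13=C14 before aqueous acid frees the carboxylic acid.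

Compound list
1 | (S)-epichlorohydrin | ClC[C@@H]1CO1 | starting material
2 | (S)-1-chloro-4-methylpent-4-en-2-ol | C=C(C)C[C@H](O)CCl | intermediate
3 | (S)-2-(2-methylprop-2-en-1-yl)oxirane | C=C(C)C[C@H]1CO1 | intermediate
4 | (S)-6-methylhept-6-en-1-yn-4-ol | C=C(C)C[C@H](O)CC#C | intermediate
5 | (R)-2,2-dimethyl-4-(prop-2-yn-1-yl)oxetane | CC1(C)C[C@@H](CC#C)O1 | intermediate
6 | 2-{(E)-3-[(2R)-4,4-dimethyloxetan-2-yl]-2-methylprop-1-en-1-yl}-4,4,5,5-tetramethyl-1,3,2-dioxaborolane | CC1(C)C[C@@H](C/C(C)=C/B2OC(C)(C)C(C)(C)O2)O1 | intermediate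
7 | (R)-4-[(E)-3-iodo-2-methylprop-2-en-1-yl]-2,2-dimethyloxetane | CC1(C)C[C@@H](C/C(C)=C/I)O1 | intermediate
8 | 5-bromo-2-methylpent-2-ene | CC(C)=CCCBr | starting material
9 | (E)-5-bromo-2-methylpent-2-enal | O=C/C(C)=C/CCBr | intermediate
10 | (E)-6-bromo-3-methylhexa-1,3-diene | C=C/C(C)=C/CCBr | intermediate
11 | 9-[(E)-6-bromo-3-methylhex-3-en-1-yl]-9-borabicyclo[3.3.1]nonane | C(C/C(C)=C/CCBr)B1C2CCCC1CCC2 | intermediate
12 | (R)-4-[(2E,6E)-9-bromo-2,6-dimethylnona-2,6-dien-1-yl]-2,2-dimethyloxetane | CC1(C)C[C@@H](C/C(C)=C/CC/C(C)=C/CCBr)O1 | intermediate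
13 | (2S,5S,9S,10S)-12-bromo-13,14,15,16-tetranorlabd-8(17)-en-2α-ol | C=C1CC[C@H]2C(C)(C)C[C@H](O)C[C@]2(C)[C@H]1CCBr | intermediate
14 | (5S,9S,10S)-12-bromo-13,14,15,16-tetranorlabd-8(17)-en-2-one | C=C1CC[C@H]2C(C)(C)CC(=O)C[C@]2(C)[C@H]1CCBr | intermediate
15 | (2R,5S,9S,10S)-12-bromo-13,14,15,16-tetranorlabd-8(17)-en-2β-ol | C=C1CC[C@H]2C(C)(C)C[C@@H](O)C[C@]2(C)[C@H]1CCBr | intermediate
16 | (2R,5S,9S,10S)-2β-acetoxy-12-bromo-13,14,15,16-tetranorlabd-8(17)-ene | C=C1CC[C@H]2C(C)(C)C[C@@H](OC(C)=O)C[C@]2(C)[C@H]1CCBr | intermediate
17 | but-2-ynoic acid | CC#CC(=O)O | starting material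
18 | (Z)-3-iodobut-2-enoic acid | C/C(I)=C/C(=O)O | intermediate
19 | [2β-acetoxy-13,14,15,16-tetranorlabd-8(17)-en-12-yl]zinc bromide | C=C1CC[C@H]2C(C)(C)C[C@@H](OC(C)=O)C[C@]2(C)[C@H]1CC[Zn]Br | intermediate
20 | trimethylsilyl (Z)-3-iodobut-2-enoate | C/C(I)=C/C(=O)O[Si](C)(C)C | intermediate
21 | trimethylsilyl (2R,5S,9S,10S)-2-acetoxylabda-8(17),13Z-dien-15-oate | C=C1CC[C@H]2C(C)(C)C[C@@H](OC(C)=O)C[C@]2(C)[C@H]1CC/C(C)=C\C(=O)O[Si](C)(C)C | intermediate
22 | (2R,5S,9S,10S)-2-acetoxylabda-8(17),13Z-dien-15-oic acid | C=C1CC[C@H]2C(C)(C)C[C@@H](OC(C)=O)C[C@]2(C)[C@H]1CC/C(C)=C\C(=O)O | target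

Total step count: 14.
Longest linear sequence: 11 steps (1, 2, 3, 4, 5, 8, 9, 10, 11, 12, 14).

Steps most likely to fail

Step 9 (bears the label).
- **What may go wrong:** electron transfer to the hindered oxetane may be too slow. The cascade may also be cut short after ring A by hydrogen loss from C20.
- **Fallback:** known chemistry, an epoxide trigger with a sacrificial oxygen on C3. It sets out from 11 and comes back at 14.

3-Methylbut-2-enal is propargylated with allenylboronic acid pinacol ester under chiral phosphoric acid catalysis to (R)-6-methylhept-5-en-1-yn-4-ol F1. Negishi carboalumination (Me3Al, Cp2ZrCl2) and iodinolysis give (R,E)-1-iodo-2,6-dimethylhepta-1,5-dien-4-ol F2. B-alkyl Suzuki–Miyaura coupling with 11 gives (4R,6E,10E)-13-bromo-2,6,10-trimethyltrideca-2,6,10-trien-4-ol F3. The Sharpless epoxidation (Ti(OiPr)4, L-(+)-diisopropyl tartrate, t-BuOOH) touches only the alkene of the allylic alcohol. It gives (1R,3E,7E)-10-bromo-1-[(2S)-3,3-dimethyloxiran-2-yl]-3,7-dimethyldeca-3,7-dien-1-ol F4. The established Cp2TiCl cascade of epoxypolyprenes closes ring A and then ring B to 12-bromo-13,14,15,16-tetranorlabd-8(17)-ene-2α,3β-diol F5, with both oxygens equatorial. One equivalent of Dess–Martin periodinane oxidises the less hindered C2 carbinol (the C3 carbinol is neopentyl) to 12-bromo-3β-hydroxy-13,14,15,16-tetranorlabd-8(17)-en-2-one F6. SmI2 in THF/MeOH then removes the α-hydroxy group and delivers 14.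

Step 3.
- **What may go wrong:** capture of the tertiary centre by the hydroxyl to give a strained ring may lose out to hydrogen loss (alkene isomerisation), to hydration, or to attack of the radical on the alkyne.
- **Fallback:** the other C–O bond (C2–O) is made instead, by double inversion. It sets out from 4 and comes back at 5.

Mukaiyama hydration (Mn(dpm)3, PhSiH3, O2) gives (R)-2-methylhept-6-yne-2,4-diol F7. Appel bromination (CBr4, PPh3) of the secondary alcohol with inversion gives (S)-4-bromo-2-methylhept-6-yn-2-ol F8. An Ag2O-assisted Williamson closure by the tertiary hydroxyl inverts C2 a second time and gives 5.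

Step 14.
- **What may go wrong:** sluggish transmetalation to a carboxylate-chelated palladium intermediate, protonation of the organozinc, or drift of the Z geometry.
- **Fallback:** an isolable ester that fluoride removes without touching the acetate. It sets out from 18 (and uses 19) and comes back at 22.

18 is esterified with 2-(trimethylsilyl)ethanol (DCC, DMAP) to 2-(trimethylsilyl)ethyl (Z)-3-iodobut-2-enoate F9. Negishi coupling with 19 gives 2-(trimethylsilyl)ethyl (2R,5S,9S,10S)-2-acetoxylabda-8(17),13Z-dien-15-oate F10, which can be purified from any E isomer. Bu4NF in THF at 0 °C then releases 22.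

Further compounds
F1 | step 9 | (R)-6-methylhept-5-en-1-yn-4-ol | CC(C)=C[C@H](O)CC#C
F2 | step 9 | (R,E)-1-iodo-2,6-dimethylhepta-1,5-dien-4-ol | CC(C)=C[C@H](O)C/C(C)=C/I
F3 | step 9 | (4R,6E,10E)-13-bromo-2,6,10-trimethyltrideca-2,6,10-trien-4-ol | CC(C)=C[C@H](O)C/C(C)=C/CC/C(C)=C/CCBr
F4 | step 9 | (1R,3E,7E)-10-bromo-1-[(2S)-3,3-dimethyloxiran-2-yl]-3,7-dimethyldeca-3,7-dien-1-ol | CC1(C)O[C@H]1[C@H](O)C/C(C)=C/CC/C(C)=C/CCBr
F5 | step 9 | 12-bromo-13,14,15,16-tetranorlabd-8(17)-ene-2α,3β-diol | C=C1CC[C@H]2C(C)(C)[C@@H](O)[C@H](O)C[C@]2(C)[C@H]1CCBr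
F6 | step 9 | 12-bromo-3β-hydroxy-13,14,15,16-tetranorlabd-8(17)-en-2-one | C=C1CC[C@H]2C(C)(C)[C@@H](O)C(=O)C[C@]2(C)[C@H]1CCBr
F7 | step 3 | (R)-2-methylhept-6-yne-2,4-diol | CC(C)(O)C[C@H](O)CC#C
F8 | step 3 | (S)-4-bromo-2-methylhept-6-yn-2-ol | CC(C)(O)C[C@@H](Br)CC#C
F9 | step 14 | 2-(trimethylsilyl)ethyl (Z)-3-iodobut-2-enoate | C/C(I)=C/C(=O)OCC[Si](C)(C)C
F10 | step 14 | 2-(trimethylsilyl)ethyl (2R,5S,9S,10S)-2-acetoxylabda-8(17),13Z-dien-15-oate | C=C1CC[C@H]2C(C)(C)C[C@@H](OC(C)=O)C[C@]2(C)[C@H]1CC/C(C)=C\C(=O)OCC[Si](C)(C)C
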